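**Strategy**

Everything rests on making the benzene ring of the umbelliferone half (C4a', C5', C6', C7', C8', C8a') from acyclic pieces with the diaryl ether oxygen already in place. That ring has oxygen on C7' and C8a', meta to each other, and carbon on C4a'; a 1,1,3-trioxygenated diene and an acetylenic aldehyde give exactly this pattern. One cycloaddition–aromatization forms C5'–C6' and C4a'–C8a' and hands over a 4-aryloxysalicylaldehyde ready for pyranone closure. Its precursor is a methyl trimethylsilyl ketene acetal diene whose 3-oxygen carries the 6,7-dimethoxycoumarin-3-yl group, made from a β-coumarinyloxy crotonate.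

Key step: step 6

Remark: the alkene geometry of 7, 8 and 9 is erased when the arene forms, so one isomer is drawn for each and any other isomer is carried through unchanged. Primed locants refer to the 7-oxycoumarin half.

**Route**

Step 1
Reactants: 1 2-hydroxy-4,5-dimethoxybenzaldehyde; 2 N-acetylglycine
Product: 3 N-(6,7-dimethoxy-2-oxo-2H-chromen-3-yl)acetamide (3-acetamido-6,7-dimethoxycoumarin)
Conditions: Ac2O, NaOAc, 110 °C
Reagents that add atoms: none
Why: Perkin-type condensation (Erlenmeyer–Plöchl variant) in which the anhydride-activated glycine methylene condenses with the aldehyde and the ortho phenol oxygen closes the lactone, the standard entry to 3-acetamidocoumarins from salicylaldehydes.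

Step 2
Reactants: 3 N-(6,7-dimethoxy-2-oxo-2H-chromen-3-yl)acetamide
Product: 5 3-hydroxy-6,7-dimethoxy-2H-chromen-2-one, via 3-amino-6,7-dimethoxycoumarin 4 (not isolated)
Conditions: 3 M aq. HCl, AcOH, reflux
Reagents that add atoms: water, O
Why: Acid hydrolysis of the enamide gives enamine 4, whose iminium tautomer is hydrolysed to the 2,3-dione that rests as its enol, the known passage from 3-acetamido- to 3-hydroxycoumarins, which the aryl methyl ethers and the lactone tolerate.

Step 3
Reactants: 5 3-hydroxy-6,7-dimethoxy-2H-chromen-2-one; 6 methyl but-2-ynoate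
Product: 7 methyl (2E)-3-[(6,7-dimethoxy-2-oxo-2H-chromen-3-yl)oxy]but-2-enoate
Conditions: Cs2CO3 (0.3 equiv), DMF, 60 °C
Reagents that add atoms: none
Why: Oxa-Michael addition of the acidic enol oxygen to the alkynoate (the classical addition of phenoxides to acetylenic esters) should give the β-aryloxy crotonate, O-attack being fixed by irreversible protonation of the vinyl anion.

Step 4
Reactants: 7 methyl (2E)-3-[(6,7-dimethoxy-2-oxo-2H-chromen-3-yl)oxy]but-2-enoate
Product: 9 3-{[(3E)-4-methoxy-4-(trimethylsilyloxy)buta-1,3-dien-2-yl]oxy}-6,7-dimethoxy-2H-chromen-2-one, via lithium dienolate 8 (not isolated)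
Conditions: LDA [LiN(iPr)2, commercial solution], TMSCl, THF, −78 °C, ester added last; volatiles removed in vacuo, dry toluene, filtered under Ar, used crude
Reagents that add atoms: chlorotrimethylsilane, C[Si](C)(C)Cl
Why: Kinetic γ-deprotonation of a β-oxy crotonate and O-silylation of the dienolate is the standard preparation of vinylketene acetal (Brassard-type) dienes, and with the silyl chloride present from the start 8 should be trapped before it or the amide can attack the lactone, which its 3-oxy and 7-methoxy donors deactivate.

Step 5
Reactants: 10 propargyl alcohol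
Product: 11 propynal (kept as a dried, titrated CH2Cl2 solution)
Conditions: activated MnO2 (10 equiv), CH2Cl2, rt; filtered through Celite, dried over 4 Å sieves
Reagents that add atoms: none
Why: Propargyl alcohol is an activated alcohol that MnO2 oxidises to the ynal without over-oxidation, and filtration leaves a neutral solution, so neat propynal is never handled.

Step 6
Reactants: 9 3-{[(3E)-4-methoxy-4-(trimethylsilyloxy)buta-1,3-dien-2-yl]oxy}-6,7-dimethoxy-2H-chromen-2-one; 11 propynal
Product: 13 4-[(6,7-dimethoxy-2-oxo-2H-chromen-3-yl)oxy]-2-hydroxybenzaldehyde, via cycloadduct ketal 12 (not isolated)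
Conditions: CH2Cl2, −20 °C → rt; then 1 M aq. HCl, THF, rt
Reagents that add atoms: none
Why: The electron-rich diene and the electron-poor ynal should combine in an asynchronous, normal-demand [4+2] cycloaddition in which the CH2 terminus (future C6') bonds first to the β-carbon of propynal (C5') and the ketene acetal carbon (C8a') then bonds to the α-carbon (C4a'), giving the 1,4-cyclohexadiene ketal 12. The closest known reaction is the Diels–Alder reaction of 1-methoxy-1-silyloxy-3-alkoxybutadienes with acetylenic esters and aldehydes, which ends in salicylate-type arenes, and here only the 3-alkoxy group is exchanged for a coumarinyloxy group. The benzene ring is closed by intermolecular [4+2] annulation and aromatized on acidic work-up, when the silyl ketal collapses with loss of methanol and of the silyl group so that the silylated oxygen remains as the phenol. No stereocentre survives, because the ketal carbon of 12 forms racemic and becomes the sp2 carbon C8a'. The regioselectivity that the step needs is secured by matched polarization, the largest HOMO coefficient lying at the CH2 terminus (pushed by all three oxygens) and the largest LUMO coefficient at the ynal β-carbon, which places the formyl group ortho to the hydroxyl and para to the aryloxy group. The chemoselectivity for C≡C over C=O is secured by excluding Lewis and protic acids until the cycloaddition is over, since carbonyl addition of such dienes is normally seen only under acid or hydrogen-bond activation.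

Step 7
Reactants: 13 4-[(6,7-dimethoxy-2-oxo-2H-chromen-3-yl)oxy]-2-hydroxybenzaldehyde
Product: 15 daphnoretin methyl ether [6,7-dimethoxy-3-(2-oxo-2H-chromen-7-yloxy)-2H-chromen-2-one], via E-cinnamate ester 14 (not isolated)
Conditions: Ph3P=CHCO2Et, PhNEt2, reflux (ca. 215 °C)
Reagents that add atoms: ethyl (triphenylphosphoranylidene)acetate, CCOC(=O)C=P(c1ccccc1)(c1ccccc1)c1ccccc1
Why: Wittig olefination of the salicylaldehyde gives E-cinnamate 14, which at this temperature should isomerize to the Z-ester and lactonize onto the ortho phenol with loss of ethanol, the established one-pot coumarin synthesis.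

**Compound list**

1 | 2-hydroxy-4,5-dimethoxybenzaldehyde | COc1cc(O)c(C=O)cc1OC | starting material
2 | N-acetylglycine | CC(=O)NCC(=O)O | starting material
3 | N-(6,7-dimethoxy-2-oxo-2H-chromen-3-yl)acetamide | CC(=O)Nc1cc2cc(OC)c(OC)cc2oc1=O | intermediate
4 | 3-amino-6,7-dimethoxy-2H-chromen-2-one (not isolated) | Nc1cc2cc(OC)c(OC)cc2oc1=O | intermediate
5 | 3-hydroxy-6,7-dimethoxy-2H-chromen-2-one | Oc1cc2cc(OC)c(OC)cc2oc1=O | intermediate
6 | methyl but-2-ynoate | CC#CC(=O)OC | starting material
7 | methyl (2E)-3-[(6,7-dimethoxy-2-oxo-2H-chromen-3-yl)oxy]but-2-enoate | C/C(Oc1cc2cc(OC)c(OC)cc2oc1=O)=C\C(=O)OC | intermediate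
8 | lithium dienolate of 7, lithium (1Z)-3-[(6,7-dimethoxy-2-oxo-2H-chromen-3-yl)oxy]-1-methoxybuta-1,3-dien-1-olate (not isolated) | C=C(Oc1cc2cc(OC)c(OC)cc2oc1=O)/C=C(\OC)[O-].[Li+] | intermediate
9 | 3-{[(3E)-4-methoxy-4-(trimethylsilyloxy)buta-1,3-dien-2-yl]oxy}-6,7-dimethoxy-2H-chromen-2-one | C=C(Oc1cc2cc(OC)c(OC)cc2oc1=O)/C=C(\OC)O[Si](C)(C)C | intermediate
10 | propargyl alcohol (prop-2-yn-1-ol) | C#CCO | starting material
11 | propynal | C#CC=O | intermediate
12 | racemic 4-[(6,7-dimethoxy-2-oxo-2H-chromen-3-yl)oxy]-6-methoxy-6-(trimethylsilyloxy)cyclohexa-1,4-diene-1-carbaldehyde (not isolated) | O=CC1=CCC(Oc2cc3cc(OC)c(OC)cc3oc2=O)=CC1(OC)O[Si](C)(C)C | intermediate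
13 | 4-[(6,7-dimethoxy-2-oxo-2H-chromen-3-yl)oxy]-2-hydroxybenzaldehyde | O=Cc1ccc(Oc2cc3cc(OC)c(OC)cc3oc2=O)cc1O | intermediate
14 | ethyl (2E)-3-{4-[(6,7-dimethoxy-2-oxo-2H-chromen-3-yl)oxy]-2-hydroxyphenyl}prop-2-enoate (not isolated) | CCOC(=O)/C=C/c1ccc(Oc2cc3cc(OC)c(OC)cc3oc2=O)cc1O | intermediate
15 | daphnoretin methyl ether, 6,7-dimethoxy-3-[(2-oxo-2H-chromen-7-yl)oxy]-2H-chromen-2-one | COc1cc2cc(Oc3ccc4ccc(=O)oc4c3)c(=O)oc2cc1OC | target

**Step count**

Total step count: 7. Longest linear sequence: 6 steps (steps 1, 2, 3, 4, 6 and 7); step 5 is a one-step branch that supplies the dienophile.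

**Steps most likely to fail**

1. Step 6. The ketene acetal may attack the formyl carbon (vinylogous aldol or cycloaddition across C=O) instead of the triple bond. The diene may also be hydrolysed, or propynal may polymerize, before cycloaddition, and aromatization may expel the silyloxy instead of the methoxy group. The fallback sets out from 1 and comes back at 15. Commercial 7-hydroxycoumarin would be O-alkylated with tert-butyl bromoacetate (K2CO3, acetone, reflux) to tert-butyl 2-[(2-oxo-2H-chromen-7-yl)oxy]acetate F1. The ester would be cleaved (TFA, CH2Cl2, rt) to 2-[(2-oxo-2H-chromen-7-yl)oxy]acetic acid F2. Perkin condensation of F2 with 1 (Ac2O, Et3N, 120 °C) would then build the 3-aryloxycoumarin ring of 15 directly, the usual route to 3-aryloxycoumarins.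

2. Step 4. The amide base or the dienolate may add to the lactone (ring opening or conjugate addition at C4), or silylation may occur on carbon. The fallback sets out from 5 and comes back at 13, bypassing the diene. Nucleophilic aromatic substitution of the oxyanion of 5 on commercial 4-fluoro-2-methoxybenzaldehyde (K2CO3, DMF, 110 °C) would give 4-[(6,7-dimethoxy-2-oxo-2H-chromen-3-yl)oxy]-2-methoxybenzaldehyde F3. Chelation-directed cleavage of only the methyl ether ortho to the formyl group (BCl3, CH2Cl2, −78 → 0 °C) would then give 13.

3. Step 3. The ambident oxyanion of 5 may react through C4 and then cyclize onto the ester, or conjugate addition to the β-methyl alkynoate may stall. The fallback sets out from 5 and 6 and comes back at 9. Hydroiodination of 6 (NaI, AcOH, 110 °C) would give methyl (2Z)-3-iodobut-2-enoate F4. Ullmann-type C–O coupling of 5 with F4 (CuI, N,N-dimethylglycine, Cs2CO3, dioxane, 80 °C) is bound to oxygen and should give, with retention, methyl (2Z)-3-[(6,7-dimethoxy-2-oxo-2H-chromen-3-yl)oxy]but-2-enoate F5, the geometric isomer of 7. Under the conditions of step 4, F5 should converge on diene 9.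

**Further compounds**

F1 | step 6 | tert-butyl 2-[(2-oxo-2H-chromen-7-yl)oxy]acetate | CC(C)(C)OC(=O)COc1ccc2ccc(=O)oc2c1
F2 | step 6 | 2-[(2-oxo-2H-chromen-7-yl)oxy]acetic acid | O=C(O)COc1ccc2ccc(=O)oc2c1
F3 | step 4 | 4-[(6,7-dimethoxy-2-oxo-2H-chromen-3-yl)oxy]-2-methoxybenzaldehyde | COc1cc(Oc2cc3cc(OC)c(OC)cc3oc2=O)ccc1C=O
F4 | step 3 | methyl (2Z)-3-iodobut-2-enoate | C/C(I)=C/C(=O)OC
F5 | step 3 | methyl (2Z)-3-[(6,7-dimethoxy-2-oxo-2H-chromen-3-yl)oxy]but-2-enoate | C/C(Oc1cc2cc(OC)c(OC)cc2oc1=O)=C/C(=O)OC
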